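Everything rests on opening ring D, a 1,4-bis(aryloxy)-3,5-dihydroxybenzene. Read as an open chain, D C6, C1, C2 and C3 map onto a but-2-enoate whose position 3 bears the ring C oxygen. D C4 and C5 map onto the acetyl unit hanging on the ring E oxygen, and the two hydroxyls are the former carbonyl oxygens. In one flask the dienolate terminus of the ring A–B–C crotonate is acylated by the ring E aryloxyacetamide (D C5–C6). The aryloxy-bearing carbanion then closes on the ester (D C3–C4), so both crowded ethers of ring D are in place before the ring exists. The crotonate comes from two Ullmann/Baeyer–Villiger cycles and an oxa-Michael addition.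

Key step: step 11

Ring labels: rings run A to G from the 2,4,6-trihydroxyphenyl end to the 3,4,5-trihydroxyphenyl end. In rings B, D and F, C1 bears the oxygen towards ring A and C4 the oxygen towards ring G. In rings C and E, C1 bears the oxygen towards ring A and C6 the oxygen towards ring G.

Remark on the chemistry (acyl donor): the ring E partner is carried as its N-methoxy-N-methylamide, which has the same aryloxyacetyl skeleton as the methyl ester. Its CH2 is far less acidic, and it stores the first adduct as a lithium chelate. The valuable dienolate is therefore neither quenched by proton transfer nor used up by the acidic acylation product.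

Remark on the chemistry (protecting groups): all seventeen phenols travel as methyl ethers. Small flanking groups keep the couplings of di-ortho-substituted phenols workable, and the building blocks can be bought. Benzyl marks only E C6–O.

Step 1
Reactants: 1 2,4,6-trimethoxybenzaldehyde
Product: 3 2,4,6-trimethoxyphenol, via aryl formate 2 (not isolated)
Conditions: 30% aq. H2O2 (1.3 equiv), H2SO4 (cat.), MeOH, 0 °C to rt
Reagents that add atoms: hydrogen peroxide, OO
Why: Acid-catalysed Dakin-type Baeyer–Villiger oxidation, in which the very electron-rich aryl group migrates to oxygen and the resulting formate is methanolysed in the same flask.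

Step 2
Reactants: 3 2,4,6-trimethoxyphenol; 4 4-bromo-2,6-dimethoxybenzaldehyde
Product: 5 2,6-dimethoxy-4-(2,4,6-trimethoxyphenoxy)benzaldehyde (ring A–B aldehyde)
Conditions: CuI (10 mol %), picolinic acid (20 mol %), K3PO4 (2 equiv), DMSO, 100 °C, argon
Reagents that add atoms: none
Why: Ullmann-type Cu-catalysed diaryl ether synthesis, for which the picolinic acid ligand suits 2,6-disubstituted phenols and the C–Br bond of 4 is unhindered and activated by the para formyl group, which also serves as the masked B C4 oxygen.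

Step 3
Reactants: 5 ring A–B aldehyde
Product: 7 2,6-dimethoxy-4-(2,4,6-trimethoxyphenoxy)phenol (ring A–B phenol), via ring A–B formate 6 (not isolated)
Conditions: mCPBA (1.2 equiv), CH2Cl2, 0 °C to rt; aq. NaHCO3 wash; K2CO3 (0.2 equiv), MeOH, rt
Reagents that add atoms: mCPBA, O=C(OO)c1cccc(Cl)c1
Why: Baeyer–Villiger oxidation of a 2,6-dialkoxybenzaldehyde followed by transesterification of the formate; aryl migration is strongly favoured and the small excess of peracid at low temperature should leave electron-rich ring A untouched.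

Step 4
Reactants: 8 5-bromo-1,2,3-trimethoxybenzene
Product: 9 6-bromo-2,3,4-trimethoxybenzaldehyde
Conditions: Cl2CHOMe (1.3 equiv), TiCl4 (2 equiv), CH2Cl2, −10 to 0 °C; ice–water
Reagents that add atoms: dichloromethyl methyl ether, COC(Cl)Cl; water, O
Why: Rieche formylation, a Friedel–Crafts-type substitution: the two free positions of 8 are equivalent and each lies ortho to one methoxy group and para to another, so a single aldehyde with bromine ortho to the formyl group is expected.

Step 5
Reactants: 7 ring A–B phenol; 9 6-bromo-2,3,4-trimethoxybenzaldehyde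
Product: 10 6-[2,6-dimethoxy-4-(2,4,6-trimethoxyphenoxy)phenoxy]-2,3,4-trimethoxybenzaldehyde (ring A–B–C aldehyde)
Conditions: CuI (20 mol %), picolinic acid (40 mol %), K3PO4 (2 equiv), DMSO, 100 °C, argon
Reagents that add atoms: none
Why: Ullmann-type coupling as in step 2, helped by the ortho formyl group of 9, which activates the C–Br bond and later becomes the C C6 oxygen, so the substitution pattern of ring C is fixed by the building block.

Step 6
Reactants: 10 ring A–B–C aldehyde
Product: 12 6-[2,6-dimethoxy-4-(2,4,6-trimethoxyphenoxy)phenoxy]-2,3,4-trimethoxyphenol (ring A–B–C phenol), via ring A–B–C formate 11 (not isolated)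
Conditions: mCPBA (1.2 equiv), CH2Cl2, 0 °C to rt; aq. NaHCO3 wash; K2CO3 (0.2 equiv), MeOH, rt, argon
Reagents that add atoms: mCPBA, O=C(OO)c1cccc(Cl)c1
Why: Baeyer–Villiger oxidation and formate methanolysis as in step 3; the migrating carbon of ring C is flanked by two oxygen substituents and migrates readily.

Step 7
Reactants: 12 ring A–B–C phenol; 13 methyl but-2-ynoate
Product: 14 methyl (E)-3-{6-[2,6-dimethoxy-4-(2,4,6-trimethoxyphenoxy)phenoxy]-2,3,4-trimethoxyphenoxy}but-2-enoate
Conditions: 13 (2 equiv), Cs2CO3 (0.5 equiv), MeCN, 60 °C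
Reagents that add atoms: none
Why: Carbonate-mediated oxa-Michael addition of a phenoxide to an ynoate, reversible under the conditions, so the more stable E isomer with the aryloxy group trans and the methyl group cis to the ester should prevail.

Step 8
Reactants: 15 2-hydroxy-4,6-dimethoxybenzaldehyde; 16 2-chloro-N-methoxy-N-methylacetamide
Product: 17 2-(2-formyl-3,5-dimethoxyphenoxy)-N-methoxy-N-methylacetamide
Conditions: K2CO3 (1.5 equiv), KI (0.1 equiv), DMF, 60 °C
Reagents that add atoms: none
Why: Williamson ether synthesis with an activated α-chloroamide; alkylating before the oxidation places the acetamide on the oxygen that becomes E C1–O, and the amide CH2 is too weakly acidic for aldol closure onto the neighbouring aldehyde.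

Step 9
Reactants: 17 2-(2-formyl-3,5-dimethoxyphenoxy)-N-methoxy-N-methylacetamide
Product: 19 2-(2-hydroxy-3,5-dimethoxyphenoxy)-N-methoxy-N-methylacetamide, via ring E formate 18 (not isolated)
Conditions: mCPBA (1.2 equiv), CH2Cl2, 0 °C to rt; aq. NaHCO3 wash; K2CO3 (0.2 equiv), MeOH, rt
Reagents that add atoms: mCPBA, O=C(OO)c1cccc(Cl)c1
Why: Baeyer–Villiger oxidation and formate methanolysis install E C6–O at the former formyl carbon, and the N-methoxy-N-methylamide is inert to peracid and to catalytic carbonate in methanol.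

Step 10
Reactants: 19 2-(2-hydroxy-3,5-dimethoxyphenoxy)-N-methoxy-N-methylacetamide
Product: 20 2-[2-(benzyloxy)-3,5-dimethoxyphenoxy]-N-methoxy-N-methylacetamide
Conditions: BnBr (1.2 equiv), K2CO3 (1.5 equiv), DMF, rt
Reagents that add atoms: benzyl bromide, BrCc1ccccc1
Why: Williamson benzylation of the only free phenol gives a group that withstands amide bases and can later be removed without touching methyl ethers.

Step 11
Reactants: 14 methyl (E)-3-aryloxybut-2-enoate of rings A–B–C; 20 ring E aryloxyacetamide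
Product: 24 2-[2-(benzyloxy)-3,5-dimethoxyphenoxy]-5-{6-[2,6-dimethoxy-4-(2,4,6-trimethoxyphenoxy)phenoxy]-2,3,4-trimethoxyphenoxy}benzene-1,3-diol (ring A–B–C–D–E pentamer diol), via lithium dienolate 21 (not isolated), via chelated adduct 22 (not isolated), via keto enoate 23 (not isolated)
Conditions: LiN(iPr)2 (1.1 equiv), THF, −78 °C; 20 (1.2 equiv), −78 to −40 °C; LiN(iPr)2 (2.5 equiv), −78 °C to rt, argon; 1 M HCl
Reagents that add atoms: none
Why: Proposed new method: LiN(iPr)2 removes a proton from the methyl group of 14 that lies cis to the ester, the CH2 terminus of dienolate 21 adds to the amide carbonyl of 20, and the lithium chelate 22 stores the new D C5–C6 bond without using up further dienolate. The second charge of base deprotonates D C6, which collapses 22 to the enolate of 23, and then removes a D C4 proton, acidified by the ketone and the ring E aryloxy group. The C4 carbanion attacks the ester carbon D C3 in a favoured 6-(enolendo)-exo-trig Dieckmann closure (equivalently, loss of methoxide from the extended enolate gives a dienylketene that closes in a 6π process), and tautomerisation of the cyclohexadienone to the resorcinol makes the closure irreversible. The closest known reaction types are the terminal acylation of lithium dienolates of 3-alkoxybut-2-enoates and dioxinones by N-methoxy-N-methylamides and the base-induced conversion of methyl 3-methoxy-5-oxohex-2-enoate or its pyranone into 5-methoxyresorcinol; their union in one flask on a chain with two aryloxy groups has not been shown. Terminal rather than ester-adjacent acylation is secured by the bulky ring C aryloxy group next to D C2 and the unhindered CH2 terminus, carbon rather than oxygen closure by forming the dianion at −78 °C before warming so that the last-formed and least stabilised carbanion reacts first, and retention of the ring C ether by the use of a non-nucleophilic amide base, since alkoxide could displace the aryloxide at D C1 by addition–elimination. No stereocentre is created, and the E geometry of 14 already places the growing chain cis to the ester as the closure requires.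

Step 12
Reactants: 24 pentamer diol
Product: 25 pentamer benzyl ether with D C3 and D C5 methoxy groups
Conditions: Me2SO4 (3 equiv), K2CO3 (4 equiv), acetone, reflux
Reagents that add atoms: dimethyl sulfate, COS(=O)(=O)OC
Why: Williamson O-methylation with a hard electrophile and a weak base favours oxygen over carbon alkylation of the phloroglucinol-type ring D and leaves E C6–O as the only site that can be unmasked next.

Step 13
Reactants: 25 pentamer benzyl ether
Product: 26 pentamer phenol with free E C6–OH
Conditions: H2 (1 atm), 10% Pd/C, EtOAc–MeOH, rt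
Reagents that add atoms: none
Why: Catalytic hydrogenolysis cleaves the single benzyl aryl ether, while methyl and diaryl ethers are inert to H2 over Pd/C.

Step 14
Reactants: 27 4-bromo-2,6-dimethoxyphenol; 28 3,4,5-trimethoxyphenylboronic acid
Product: 29 5-bromo-1,3-dimethoxy-2-(3,4,5-trimethoxyphenoxy)benzene (ring F–G bromide)
Conditions: 28 (2 equiv), Cu(OAc)2 (0.3 equiv), pyridine (3 equiv), 4 Å MS, O2 (1 atm), CH2Cl2, rt
Reagents that add atoms: none
Why: Chan–Lam coupling, an oxidative Cu-mediated O-arylation at room temperature, accepts 2,6-disubstituted phenols and leaves the aryl bromide intact because no insertion into the C–Br bond takes place.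

Step 15
Reactants: 26 pentamer phenol; 29 ring F–G bromide
Product: 30 heptadeca-O-methyl ether of the target (ring A–G heptamer)
Conditions: 29 (1.5 equiv), CuI (20 mol %), picolinic acid (40 mol %), K3PO4 (3 equiv), DMSO, 100 °C, argon
Reagents that add atoms: none
Why: Ullmann-type coupling under the hindered-phenol conditions of steps 2 and 5; the C–Br carbon of 29 has two ortho hydrogens, so all steric demand lies on the phenol side, and 29 can be used in excess.

Step 16
Reactants: 30 heptadeca-O-methyl ether
Product: 31 CNP0351377.0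
Conditions: BBr3 (50 equiv), CH2Cl2, −78 °C to rt, argon; ice–water; reversed-phase chromatography with degassed solvents
Reagents that add atoms: none
Why: Lewis-acid ether cleavage, in which each methoxy oxygen binds boron and bromide attacks the methyl carbon in an SN2 step, whereas the six diaryl ether bonds offer no sp3 carbon and persist, and hydrolysis of the aryl borates frees the seventeen phenols.

Compound list
1 | 2,4,6-trimethoxybenzaldehyde | COc1cc(OC)c(C=O)c(OC)c1 | starting material
2 | 2,4,6-trimethoxyphenyl formate | COc1cc(OC)c(OC=O)c(OC)c1 | intermediate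
3 | 2,4,6-trimethoxyphenol | COc1cc(OC)c(O)c(OC)c1 | intermediate
4 | 4-bromo-2,6-dimethoxybenzaldehyde | COc1cc(Br)cc(OC)c1C=O | starting material
5 | 2,6-dimethoxy-4-(2,4,6-trimethoxyphenoxy)benzaldehyde | COc1cc(OC)c(Oc2cc(OC)c(C=O)c(OC)c2)c(OC)c1 | intermediate
6 | 2,6-dimethoxy-4-(2,4,6-trimethoxyphenoxy)phenyl formate | COc1cc(OC)c(Oc2cc(OC)c(OC=O)c(OC)c2)c(OC)c1 | intermediate
7 | 2,6-dimethoxy-4-(2,4,6-trimethoxyphenoxy)phenol | COc1cc(OC)c(Oc2cc(OC)c(O)c(OC)c2)c(OC)c1 | intermediate
8 | 5-bromo-1,2,3-trimethoxybenzene | COc1cc(Br)cc(OC)c1OC | starting material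
9 | 6-bromo-2,3,4-trimethoxybenzaldehyde | COc1cc(Br)c(C=O)c(OC)c1OC | intermediate
10 | 6-[2,6-dimethoxy-4-(2,4,6-trimethoxyphenoxy)phenoxy]-2,3,4-trimethoxybenzaldehyde | COc1cc(OC)c(Oc2cc(OC)c(Oc3cc(OC)c(OC)c(OC)c3C=O)c(OC)c2)c(OC)c1 | intermediate
11 | 6-[2,6-dimethoxy-4-(2,4,6-trimethoxyphenoxy)phenoxy]-2,3,4-trimethoxyphenyl formate | COc1cc(OC)c(Oc2cc(OC)c(Oc3cc(OC)c(OC)c(OC)c3OC=O)c(OC)c2)c(OC)c1 | intermediate
12 | 6-[2,6-dimethoxy-4-(2,4,6-trimethoxyphenoxy)phenoxy]-2,3,4-trimethoxyphenol | COc1cc(OC)c(Oc2cc(OC)c(Oc3cc(OC)c(OC)c(OC)c3O)c(OC)c2)c(OC)c1 | intermediate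
13 | methyl but-2-ynoate | CC#CC(=O)OC | starting material
14 | methyl (E)-3-{6-[2,6-dimethoxy-4-(2,4,6-trimethoxyphenoxy)phenoxy]-2,3,4-trimethoxyphenoxy}but-2-enoate | COC(=O)/C=C(\C)Oc1c(OC)c(OC)c(OC)cc1Oc1c(OC)cc(Oc2c(OC)cc(OC)cc2OC)cc1OC | intermediate
15 | 2-hydroxy-4,6-dimethoxybenzaldehyde | COc1cc(O)c(C=O)c(OC)c1 | starting material
16 | 2-chloro-N-methoxy-N-methylacetamide | CON(C)C(=O)CCl | starting material
17 | 2-(2-formyl-3,5-dimethoxyphenoxy)-N-methoxy-N-methylacetamide | CON(C)C(=O)COc1cc(OC)cc(OC)c1C=O | intermediate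
18 | 2,4-dimethoxy-6-{2-[methoxy(methyl)amino]-2-oxoethoxy}phenyl formate | CON(C)C(=O)COc1cc(OC)cc(OC)c1OC=O | intermediate
19 | 2-(2-hydroxy-3,5-dimethoxyphenoxy)-N-methoxy-N-methylacetamide | CON(C)C(=O)COc1cc(OC)cc(OC)c1O | intermediate
20 | 2-[2-(benzyloxy)-3,5-dimethoxyphenoxy]-N-methoxy-N-methylacetamide | CON(C)C(=O)COc1cc(OC)cc(OC)c1OCc1ccccc1 | intermediate
21 | lithium dienolate of 14 (1-methoxy-3-aryloxybuta-1,3-dien-1-olate) | [Li+].C=C(C=C([O-])OC)Oc1c(OC)c(OC)c(OC)cc1Oc1c(OC)cc(Oc2c(OC)cc(OC)cc2OC)cc1OC | intermediate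
22 | lithium alkoxide adduct of 21 to 20 (racemic, transient carbinolamine carbon at D C5) | [Li+].COC(=O)/C=C(\CC([O-])(COc1cc(OC)cc(OC)c1OCc1ccccc1)N(C)OC)Oc1c(OC)c(OC)c(OC)cc1Oc1c(OC)cc(Oc2c(OC)cc(OC)cc2OC)cc1OC | intermediate
23 | methyl (E)-6-[2-(benzyloxy)-3,5-dimethoxyphenoxy]-5-oxo-3-(ring A–B–C aryloxy)hex-2-enoate, present as its enolate | COC(=O)/C=C(\CC(=O)COc1cc(OC)cc(OC)c1OCc1ccccc1)Oc1c(OC)c(OC)c(OC)cc1Oc1c(OC)cc(Oc2c(OC)cc(OC)cc2OC)cc1OC | intermediate
24 | ring A–B–C–D–E pentamer with free D C3 and D C5 hydroxyls and benzyl on E C6–O | COc1cc(OC)c(Oc2cc(OC)c(Oc3cc(OC)c(OC)c(OC)c3Oc3cc(O)c(Oc4cc(OC)cc(OC)c4OCc4ccccc4)c(O)c3)c(OC)c2)c(OC)c1 | intermediate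
25 | pentamer benzyl ether with D C3 and D C5 methoxy groups | COc1cc(OC)c(Oc2cc(OC)c(Oc3cc(OC)c(OC)c(OC)c3Oc3cc(OC)c(Oc4cc(OC)cc(OC)c4OCc4ccccc4)c(OC)c3)c(OC)c2)c(OC)c1 | intermediate
26 | pentamer phenol with free E C6–OH | COc1cc(OC)c(Oc2cc(OC)c(Oc3cc(OC)c(OC)c(OC)c3Oc3cc(OC)c(Oc4cc(OC)cc(OC)c4O)c(OC)c3)c(OC)c2)c(OC)c1 | intermediate
27 | 4-bromo-2,6-dimethoxyphenol | COc1cc(Br)cc(OC)c1O | starting material
28 | 3,4,5-trimethoxyphenylboronic acid | COc1cc(B(O)O)cc(OC)c1OC | starting material
29 | 5-bromo-1,3-dimethoxy-2-(3,4,5-trimethoxyphenoxy)benzene | COc1cc(Oc2c(OC)cc(Br)cc2OC)cc(OC)c1OC | intermediate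
30 | heptadeca-O-methyl ether of the target | COc1cc(OC)c(Oc2cc(OC)c(Oc3cc(OC)c(OC)c(OC)c3Oc3cc(OC)c(Oc4cc(OC)cc(OC)c4Oc4cc(OC)c(Oc5cc(OC)c(OC)c(OC)c5)c(OC)c4)c(OC)c3)c(OC)c2)c(OC)c1 | intermediate
31 | CNP0351377.0 | Oc1cc(O)c(Oc2cc(O)c(Oc3cc(O)c(O)c(O)c3Oc3cc(O)c(Oc4cc(O)cc(O)c4Oc4cc(O)c(Oc5cc(O)c(O)c(O)c5)c(O)c4)c(O)c3)c(O)c2)c(O)c1 | target

Total step count: 16. Longest linear sequence: 11 steps (1, 2, 3, 5, 6, 7, 11, 12, 13, 15, 16).

Steps most likely to fail

Step 11 (bears the label). Four things may go wrong: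
- the ring C aryloxide may be expelled from the dienolate by β-elimination towards the allenoate;
- acylation may occur at the ester-adjacent carbon;
- closure may run through oxygen to a pyranone;
- the reaction may stop at the open-chain enolate.

The fallback uses only reaction types already run in steps 2, 3, 5 and 6 and brings ring D in as a ready-made arene. It sets out from phenol 12. Ullmann coupling with bromoaldehyde 4 (CuI, picolinic acid, K3PO4, DMSO, 100 °C) should give the ring A–B–C–D aldehyde F1. mCPBA and then K2CO3 in MeOH lead through the tetramer formate F2 to the ring A–B–C–D phenol F3. A second Ullmann coupling, with purchased 2-bromo-4,6-dimethoxybenzaldehyde F4, gives the pentamer aldehyde F5. Baeyer–Villiger oxidation through the pentamer formate F6 with methanolysis comes back to the route at phenol 26, so steps 7 to 13 are bypassed.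

Step 16. The seventeen ethers may be cleaved incompletely as boron aryloxides precipitate. The pyrogallol-type rings C and G may also oxidise in air during isolation of the free polyphenol. The fallback sets out from 30. The crude product of the BBr3 cleavage is not purified as the free phenol but acetylated at once (Ac2O, pyridine, DMAP cat., rt) to the heptadecaacetate F7. F7 is stable in air and can be purified on silica. Fractions that still hold methoxy groups are separated there and cleaved again. Acid methanolysis of F7 (HCl in degassed MeOH, rt, argon) then comes back to the route at 31 with only volatile by-products.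

Step 15. The coupling may be slow at a phenol flanked by a methoxy group and a large aryloxy group, so that hydrodebromination of the electron-rich bromide overtakes ether formation. The fallback sets out from 26 and adds rings F and G one at a time with a more reactive electrophile. Coupling with bromoaldehyde 4 gives the hexamer aldehyde F8. The C–Br bond of 4 is activated by the para formyl group and is also open to uncatalysed nucleophilic aromatic substitution in hot DMSO. mCPBA and then K2CO3 in MeOH lead through the hexamer formate F9 to the hexamer phenol F10. Chan–Lam coupling of F10 with boronic acid 28 under the conditions of step 14 comes back to the route at 30.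

Further compounds
F1 | step 11 | ring A–B–C–D aldehyde, 4-(ring A–B–C aryloxy)-2,6-dimethoxybenzaldehyde | COc1cc(OC)c(Oc2cc(OC)c(Oc3cc(OC)c(OC)c(OC)c3Oc3cc(OC)c(C=O)c(OC)c3)c(OC)c2)c(OC)c1
F2 | step 11 | tetramer formate, 4-(ring A–B–C aryloxy)-2,6-dimethoxyphenyl formate | COc1cc(OC)c(Oc2cc(OC)c(Oc3cc(OC)c(OC)c(OC)c3Oc3cc(OC)c(OC=O)c(OC)c3)c(OC)c2)c(OC)c1
F3 | step 11 | ring A–B–C–D phenol, 4-(ring A–B–C aryloxy)-2,6-dimethoxyphenol | COc1cc(OC)c(Oc2cc(OC)c(Oc3cc(OC)c(OC)c(OC)c3Oc3cc(OC)c(O)c(OC)c3)c(OC)c2)c(OC)c1
F4 | step 11 | 2-bromo-4,6-dimethoxybenzaldehyde (purchased) | COc1cc(Br)c(C=O)c(OC)c1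
F5 | step 11 | pentamer aldehyde, 2-(ring A–B–C–D aryloxy)-4,6-dimethoxybenzaldehyde | COc1cc(OC)c(Oc2cc(OC)c(Oc3cc(OC)c(OC)c(OC)c3Oc3cc(OC)c(Oc4cc(OC)cc(OC)c4C=O)c(OC)c3)c(OC)c2)c(OC)c1
F6 | step 11 | pentamer formate, 2-(ring A–B–C–D aryloxy)-4,6-dimethoxyphenyl formate | COc1cc(OC)c(Oc2cc(OC)c(Oc3cc(OC)c(OC)c(OC)c3Oc3cc(OC)c(Oc4cc(OC)cc(OC)c4OC=O)c(OC)c3)c(OC)c2)c(OC)c1
F7 | step 16 | heptadecaacetate of 31 | CC(=O)Oc1cc(OC(C)=O)c(Oc2cc(OC(C)=O)c(Oc3cc(OC(C)=O)c(OC(C)=O)c(OC(C)=O)c3Oc3cc(OC(C)=O)c(Oc4cc(OC(C)=O)cc(OC(C)=O)c4Oc4cc(OC(C)=O)c(Oc5cc(OC(C)=O)c(OC(C)=O)c(OC(C)=O)c5)c(OC(C)=O)c4)c(OC(C)=O)c3)c(OC(C)=O)c2)c(OC(C)=O)c1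
F8 | step 15 | hexamer aldehyde, 4-(pentamer aryloxy)-2,6-dimethoxybenzaldehyde | COc1cc(OC)c(Oc2cc(OC)c(Oc3cc(OC)c(OC)c(OC)c3Oc3cc(OC)c(Oc4cc(OC)cc(OC)c4Oc4cc(OC)c(C=O)c(OC)c4)c(OC)c3)c(OC)c2)c(OC)c1
F9 | step 15 | hexamer formate, 4-(pentamer aryloxy)-2,6-dimethoxyphenyl formate | COc1cc(OC)c(Oc2cc(OC)c(Oc3cc(OC)c(OC)c(OC)c3Oc3cc(OC)c(Oc4cc(OC)cc(OC)c4Oc4cc(OC)c(OC=O)c(OC)c4)c(OC)c3)c(OC)c2)c(OC)c1
F10 | step 15 | hexamer phenol, 4-(pentamer aryloxy)-2,6-dimethoxyphenol | COc1cc(OC)c(Oc2cc(OC)c(Oc3cc(OC)c(OC)c(OC)c3Oc3cc(OC)c(Oc4cc(OC)cc(OC)c4Oc4cc(OC)c(O)c(OC)c4)c(OC)c3)c(OC)c2)c(OC)c1
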